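The constants used here belong to no real substance, and the outcome is calculated.

At early times substrate and partner build intermediate A, and target has to wait for two further steps.

    substrate + partner → intermediate A (k1 = 4.8 × 10⁻⁵ M⁻¹ s⁻¹)
    second reagent + intermediate A → intermediate B (k2 = 1.5 × 10⁻⁵ M⁻¹ s⁻¹)
    third reagent + intermediate B → target (k3 = 1.5 × 10⁻⁵ M⁻¹ s⁻¹)
    substrate + second reagent → side product A (k4 = 3.7 × 10⁻⁶ M⁻¹ s⁻¹)
    substrate + intermediate B → side product B (k5 = 6.1 × 10⁻⁶ M⁻¹ s⁻¹)
    target ⇌ isomer of the product (K6 = 1.6, k6 = 1.8 × 10⁻⁶ s⁻¹)

common to all: substrate 0.50 M; second reagent 1.50 equiv; third reagent 2.00 equiv; time 50 h

| flask | partner |
|---|---|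
| Monday's | 0.500 equiv |
| Saturday's | 1.20 equiv |

- percentages count the substrate that a species holds: one side product B counts as two
- run time (Monday's): 50 h

* which of the two there is more of at the end, Monday's (target / side product A)
* which of the two there is more of at the end, Saturday's (target / side product A)
* final target, as a percentage of the substrate charged, in Monday's
* final target, as a percentage of the substrate charged, in Saturday's

I wrote the balance of the partner, the limiting reagent in Monday's flask. Partner that reacts becomes intermediate A, then intermediate B, and from there target, its isomer or side product B; I left that last branch out of the reckoning. In Monday's flask second reagent and third reagent stand in excess over partner, so I held them at their charges. That made the two later steps pseudo-first-order, at 0.0405 h⁻¹ and 0.0540 h⁻¹.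

Two extreme flasks could then be solved. In the first, everything enters the chain at the start, and 67.4% of it has passed both steps at the end of the run. In the second, material enters evenly across the run. The share of that even stream which has passed both steps by the end, 32.2%, I call the even-feed passage.

In Monday's flask the half-life of substrate by the partner step, with partner held as charged, 16 h, is shorter than the run, so entry leans early, though it is not instantaneous. I therefore expected target plus isomer between 16.1% and 33.7% of the substrate charged. In Saturday's flask partner exceeds substrate, so I took the substrate charge as the ceiling on entry, though side product A draws on the same substrate. Keeping the same two rates, I expected between 32.2% and 67.4%.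

Mine was a window on target plus isomer. The forecast gave a figure on target: 17% (15% to 19%) in Monday's flask with side product A ahead, and 31% (28% to 34%) in Saturday's with target ahead, saying of target plus isomer in Monday's flask that “roughly 89% of that remains as target”.

The simulation gave target 16.6% against side product A 21.7% in Monday's flask, and target 30.7% against 11.3% in Saturday's, both target figures inside the forecast's ranges. Target plus isomer stood at 18.7% in Monday's flask and 34.7% in Saturday's, each above its even-feed figure. A neighbouring flask ran Monday's recipe at 0.30 M of substrate, with the same equivalents and time. Its chain rates are lower, at 0.0243 h⁻¹ and 0.0324 h⁻¹, so the even-feed passage becomes 17.0%, which on the partner's charge gives 8.50%. That flask read target 8.02% and isomer 0.863%, together 8.88%.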